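## Analysis of the target

The target (17) is quercetin 3',4'-bis(hydrogen sulfate), a 2-aryl-3-hydroxy-4H-chromen-4-one. Ring A (C4a to C8a) carries free hydroxyls at C5 and C7, ring C is the gamma-pyranone with an enolic hydroxyl at C3, and ring B carries two neighbouring sulfate monoesters at C3' and C4'. The target has no stereocentre, so any stereocentre made on the way is transient and needs no control. The sensitive groups are the aryl sulfate monoesters. They are strongly acidic, are lost by acid-catalysed hydrolysis and do not tolerate silica chromatography, so they must come last and be handled as salts. The free catechol and the flavonol enol are also easily oxidised under basic, aerobic conditions. The main difficulty is differentiating five hydroxyl groups so that only the two catechol oxygens are sulfated, and placing two anionic groups on adjacent carbons. The carbon skeleton is simple: ring A has the oxygenation pattern of a 2,4,6-trioxygenated benzaldehyde and ring B that of a catechol with a two-carbon side chain. The strategy rests on ring C at the dihydro level, where C4 is a ketone and C3 a secondary alcohol on adjacent carbons. This alpha-ketol can be made directly from two aldehyde carbons, and the remaining ring C link O1–C2 is an ordinary aryl alkyl ether.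

## Retrosynthetic reasoning

**17 back to 14.** The two S–O bonds of the sulfate esters are cut first, and the hydrogens on O3, O5 and O7 are replaced in thought by benzyl groups. This leads through salt 16 and its tribenzyl ether 15 to catechol 14. The sulfates are the most labile and most polar groups, so only a neutral hydrogenolysis and a proton exchange should follow them. The forward steps must sulfate two adjacent phenols completely and then remove three benzyl ethers without touching S–O bonds or the C2=C3 double bond.

**14 back to 12.** The catechol of 14 is masked as the diphenylmethylene ketal in 13, and the O3–benzyl bond of 13 is cut to give flavonol 12. The ketal is cleaved by aqueous acid while benzyl ethers stay, which exposes exactly the two oxygens to be sulfated. O3 can only be benzylated once ring C is aromatic, so this ether is made after the oxidation.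

**12 back to 11.** Adding two hydrogens across C2=C3 in thought gives the dihydroflavonol 11. This reveals the ketone at C4 next to a carbinol at C3. The forward step is a dehydrogenation, and the two stereocentres of 11 disappear in it.

**11 back to 10.** The C3–C4 bond is cut so that both carbons become formyl carbons of dialdehyde 10. This is preferred to a cut at C4–C4a, which would need acylation of a protected trioxygenated arene with a fragile alpha-oxygenated acid. It is also preferred to a cut at C2–C3, which would need a chalcone and a separate oxidation to bring in the C3 oxygen. Here the C3 oxygen, the C4 carbonyl and ring C all arise in one catalytic, redox-neutral step. The forward reaction must favour cyclisation over intermolecular coupling and aldol chemistry.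

**10 back to 8.** Both formyl groups of 10 are traced through diol 9 to the ester aldehyde 8. The enolisable alpha-aryl-alpha-aryloxy aldehyde could not survive the basic ether formation, whereas a methyl ester can. A reduction and a double oxidation are the price.

**8 back to 2 and 7.** The O1–C2 ether bond is cut between the phenol oxygen of 2 and the benzylic, ester-activated carbon of bromide 7. This is the convergent joint of the ring A and ring B fragments and uses a carbon that is doubly activated for substitution.

**Fragments.** Phenol 2 comes from 1 by benzylation of the two more reactive hydroxyls. Bromide 7 comes from ester 6 by benzylic bromination, 6 from catechol ester 4 and dichloride 5, and 4 from acid 3.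

## Alternatives that were turned down

**Alternative 1:** Ring A is cut at C4a–C5 and ring C at O1–C2, leading back to the open poly-beta-carbonyl ester A1, carried in partly masked form. In the forward key step Mg(OMe)2 would template the chain so that the methylene between two ketones (the later C4a) attacks the ester carbon (the later C5) in a Claisen condensation and the ring aromatises. Mild anhydrous acid would then condense the C8a hydroxyl onto the aryl ketone carbon to give flavone A2.
- For it: it follows the biosynthetic logic and needs no oxidation after ring formation. A2 already carries the O3 benzyl ether and the catechol ketal, and on that point it is as strong as the chosen route.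
- Against it: A1 needs several iterative acylations with masking. The chain can also fold by aldol closure or close to a pyranone, and the acidic benzyloxy methine between two carbonyls invites retro-Claisen cleavage. A2 has a free 7-hydroxyl, which would have to be benzylated before sulfation.
- Comparison: the route spends its effort building a ring A that the chosen route takes intact from 1 in one step. The chosen strategy offers a short convergent assembly from stable aromatic pieces.

**Alternative 2:** Three bonds are cut, C4a–C4, C4–C3 and O1–C2, giving aryl iodide A3, alkyne A4 and carbon monoxide A5. In the forward step zerovalent palladium, formed from PdCl2(PPh3)2 in a secondary amine, would insert into the C–I bond and take up A5. The aroyl palladium species would couple with A4 to an alkynone, and after amine cleavage of the ortho acetate the phenoxide would close 6-endo onto the ynone to give flavone A6.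
- For it: it is the most convergent plan. It reaches the flavone core in fewer steps than the chosen route needs for 12, and on skeleton economy it is stronger.
- Against it: A6 has hydrogen at C3. The C3 oxygen would have to be added afterwards by protection of O5 and O7 and oxidation of an electron-rich flavone, which costs at least three further steps of uncertain efficiency. Closure in the 5-exo sense to an aurone and direct non-carbonylative coupling at the hindered iodide are further competitors.
- Comparison: the chosen strategy builds the C3 oxygen in the same step that forms the ring, so no late C–H oxidation is needed.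

**Alternative 3:** Ring A is cut across C5–C6, C7–C8 and C4a–C5, keeping ring C as a pyranone derived from kojic acid A7 and elaborated to diazoketone A8. In the forward step irradiation of A8 would trigger a Wolff rearrangement to a pyranonyl ketene, which would add [2+2] to ynol ether A9. Warming would open the cyclobutenone to a dienylketene, which would close by six-electron electrocyclisation onto the pyranone carbon that becomes C4a and tautomerise to phenol A10 (a Danheiser benzannulation).
- For it: the alkyne polarisation fixes the ring A oxygen pattern. A10 has benzyl groups on O3 and O7, a chelated and unreactive 5-hydroxyl and the ketal. The end game would be only ketal hydrolysis, sulfation and hydrogenolysis, one step shorter than the chosen end game and without a late oxidation.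
- Against it: the preparation of A8 from A7 is long and needs arylation next to the benzyloxy group and a hazardous diazoalkane acylation. A9 is thermally labile and not a shelf compound. The 4-pyranone chromophore is itself photoreactive, and the electrocyclisation must engage an electron-poor, cross-conjugated double bond.
- Comparison: the chosen strategy accepts one more protecting-group step at the end, but takes both aromatic rings from commercial materials and places its single risky step on a precursor seven steps from them.

Key step: step 8

Assumption: the target is taken as the free bis(hydrogen sulfate) as written and is released from its salt by cold cation exchange in the last operation; in practice it is best stored as a salt. All chiral intermediates are racemic, since the target has no stereocentre.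

## Route

Step 1
Reactants: 1 2,4,6-trihydroxybenzaldehyde
Product: 2 2,4-bis(benzyloxy)-6-hydroxybenzaldehyde
Conditions: BnBr (2.1 equiv), K2CO3, DMF, 0 °C → rt
Reagents that add atoms: benzyl bromide, BrCc1ccccc1
Why: Williamson ether synthesis; the para hydroxyl and then one ortho hydroxyl should react, after which the last hydroxyl is held in a hydrogen bond to the formyl oxygen and is much less nucleophilic.

Step 2
Reactants: 3 3,4-dihydroxyphenylacetic acid
Product: 4 methyl 3,4-dihydroxyphenylacetate
Conditions: MeOH, H2SO4 (cat.), reflux
Reagents that add atoms: methanol, CO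
Why: Fischer esterification; the ester is needed because a free acid would be turned into its acid chloride by the dichloride of the next step.

Step 3
Reactants: 4 methyl 3,4-dihydroxyphenylacetate; 5 dichlorodiphenylmethane
Product: 6 methyl (2,2-diphenyl-1,3-benzodioxol-5-yl)acetate
Conditions: neat (or Ph2O), 175 °C, N2 stream
Reagents that add atoms: none
Why: Thermal ketalisation of a catechol with a geminal dichloride, driven by loss of HCl; the diphenylmethylene ketal is stable to hydride, base and oxidants and is later removed by aqueous acid in the presence of benzyl ethers.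

Step 4
Reactants: 6 methyl (2,2-diphenyl-1,3-benzodioxol-5-yl)acetate
Product: 7 racemic methyl bromo(2,2-diphenyl-1,3-benzodioxol-5-yl)acetate
Conditions: NBS, AIBN (cat.), PhCF3, 85 °C
Reagents that add atoms: N-bromosuccinimide, O=C1CCC(=O)N1Br
Why: Wohl–Ziegler bromination; the radical is both benzylic and alpha to the ester, the ketal carbon bears no hydrogen, and the non-polar radical conditions should suppress ring bromination.

Step 5
Reactants: 2 2,4-bis(benzyloxy)-6-hydroxybenzaldehyde; 7 racemic methyl bromo(2,2-diphenyl-1,3-benzodioxol-5-yl)acetate
Product: 8 racemic methyl 2-[3,5-bis(benzyloxy)-2-formylphenoxy]-2-(2,2-diphenyl-1,3-benzodioxol-5-yl)acetate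
Conditions: K2CO3, DMF, rt
Reagents that add atoms: none
Why: Williamson ether synthesis by SN2 displacement at a carbon activated by both the aryl group and the ester; mild carbonate at room temperature should keep the product from aldol closure onto the ortho formyl group.

Step 6
Reactants: 8 racemic methyl 2-[3,5-bis(benzyloxy)-2-formylphenoxy]-2-(2,2-diphenyl-1,3-benzodioxol-5-yl)acetate
Product: 9 racemic 2-[3,5-bis(benzyloxy)-2-(hydroxymethyl)phenoxy]-2-(2,2-diphenyl-1,3-benzodioxol-5-yl)ethanol
Conditions: LiAlH4, THF, 0 °C; then H2O, aq. NaOH
Reagents that add atoms: none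
Why: Hydride reduction of the ester and the aldehyde to the diol; ethers and ketal are inert, and the basic work-up protects the acid-sensitive trioxygenated benzylic alcohol.

Step 7
Reactants: 9 racemic 2-[3,5-bis(benzyloxy)-2-(hydroxymethyl)phenoxy]-2-(2,2-diphenyl-1,3-benzodioxol-5-yl)ethanol
Product: 10 racemic 2,4-bis(benzyloxy)-6-[1-(2,2-diphenyl-1,3-benzodioxol-5-yl)-2-oxoethoxy]benzaldehyde
Conditions: Dess–Martin periodinane, NaHCO3, CH2Cl2, 0 °C → rt; used crude at once
Reagents that add atoms: none
Why: Dess–Martin oxidation of both primary alcohols under buffered, nearly neutral conditions; it is chosen over an activated-DMSO oxidation because the very electron-rich benzylic alcohol could ionise from an alkoxysulfonium salt, and because no amine base touches the enolisable aldehyde.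

Step 8
Reactants: 10 racemic 2,4-bis(benzyloxy)-6-[1-(2,2-diphenyl-1,3-benzodioxol-5-yl)-2-oxoethoxy]benzaldehyde
Product: 11 racemic trans-5,7-bis(benzyloxy)-2-(2,2-diphenyl-1,3-benzodioxol-5-yl)-3-hydroxychroman-4-one (drawn as the 2R,3R enantiomer)
Conditions: 3-benzyl-5-(2-hydroxyethyl)-4-methylthiazolium chloride (20 mol %), Et3N (40 mol %), degassed EtOH–THF, 0.02 M, 60 °C, Ar
Reagents that add atoms: none
Why: Et3N deprotonates the thiazolium salt to the thiazol-2-ylidene, which adds to a formyl group and after proton transfer gives the Breslow enaminol, an acyl anion equivalent; this attacks the second formyl carbon in the same molecule, and proton transfer with loss of the carbene forms C3–C4 and the alpha-ketol. The closest known reaction type is the carbene-catalysed intramolecular crossed benzoin cyclisation of tethered dicarbonyl compounds to 3-hydroxychroman-4-ones. Ring C closes in the 6-exo-trig mode. C2 is brought in racemic from 10 and C3 is new; because C3 is alpha to the ketone it epimerises through the enol under Et3N, so thermodynamic control should favour the trans isomer with aryl and hydroxyl both equatorial. Cyclisation must outrun intermolecular benzoin and aldol reactions, which high dilution and the six-membered transition state should secure, and the 5-exo aldol adduct of the enolisable aldehyde cannot dehydrate at its quaternary carbon and should revert. The donor sense need not be controlled: the aryl aldehyde as donor gives 11 directly, whereas the aliphatic aldehyde as donor gives the isomeric 4-hydroxy-3-ketone, which shares its enediol with 11, can isomerise to the conjugated aryl ketone and is in any case oxidised to the same flavonol in step 9. Both stereocentres are erased there, so no stereocontrol is required.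

Step 9
Reactants: 11 racemic trans-5,7-bis(benzyloxy)-2-(2,2-diphenyl-1,3-benzodioxol-5-yl)-3-hydroxychroman-4-one
Product: 12 5,7-bis(benzyloxy)-2-(2,2-diphenyl-1,3-benzodioxol-5-yl)-3-hydroxy-4H-chromen-4-one
Conditions: I2 (20 mol %), DMSO, 100 °C
Reagents that add atoms: none
Why: Iodine-mediated dehydrogenation with DMSO as terminal oxidant (Kornblum-type reoxidation of HI); iodination of the enediol at C3 and loss of HI should give the 3,4-dione, which tautomerises to the aromatic flavonol, and either ketol regioisomer from step 8 passes through the same enediol.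

Step 10
Reactants: 12 5,7-bis(benzyloxy)-2-(2,2-diphenyl-1,3-benzodioxol-5-yl)-3-hydroxy-4H-chromen-4-one
Product: 13 3,5,7-tris(benzyloxy)-2-(2,2-diphenyl-1,3-benzodioxol-5-yl)-4H-chromen-4-one
Conditions: BnBr, K2CO3, DMF, 50 °C
Reagents that add atoms: benzyl bromide, BrCc1ccccc1
Why: Williamson etherification of the acidic enolic 3-hydroxyl, the only free hydroxyl in 12, so that it cannot be sulfated later.

Step 11
Reactants: 13 3,5,7-tris(benzyloxy)-2-(2,2-diphenyl-1,3-benzodioxol-5-yl)-4H-chromen-4-one
Product: 14 3,5,7-tris(benzyloxy)-2-(3,4-dihydroxyphenyl)-4H-chromen-4-one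
Conditions: AcOH–H2O (4:1), reflux, Ar
Reagents that add atoms: none
Why: Acid hydrolysis of the diaryl ketal through the stabilised diphenylmethyl cation; benzyl ethers should survive this weak acid, and partial loss of the peri O5 benzyl group would be harmless because a chelated 5-hydroxyl is not sulfated.

Step 12
Reactants: 14 3,5,7-tris(benzyloxy)-2-(3,4-dihydroxyphenyl)-4H-chromen-4-one
Product: 15 bis(triethylammonium) 4-[3,5,7-tris(benzyloxy)-4-oxo-4H-chromen-2-yl]-1,2-phenylene bis(sulfate)
Conditions: SO3·NMe3 (10 equiv), Et3N, MeCN, 100 °C (sealed tube); Sephadex LH-20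
Reagents that add atoms: sulfur trioxide–trimethylamine complex, C[N+](C)(C)S(=O)(=O)[O-]; triethylamine, CCN(CC)CC
Why: O-sulfation of phenols by sulfur trioxide transfer from an amine complex; a large excess and heat should force the second sulfation next to the first sulfate, and the two catechol oxygens are the only free hydroxyls.

Step 13
Reactants: 15 bis(triethylammonium) 4-[3,5,7-tris(benzyloxy)-4-oxo-4H-chromen-2-yl]-1,2-phenylene bis(sulfate)
Product: 17 4-(3,5,7-trihydroxy-4-oxo-4H-chromen-2-yl)-1,2-phenylene bis(hydrogen sulfate), via bis(triethylammonium) quercetin 3',4'-disulfate 16 (not isolated)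
Conditions: H2 (1 atm), 10% Pd/C, MeOH–H2O, rt; filter; Dowex 50W (H+ form), H2O, 0 °C; freeze-dry
Reagents that add atoms: none
Why: Hydrogenolysis of the three benzyl ethers under neutral conditions, which aryl sulfate salts and the flavonol double bond should tolerate, followed by cation exchange that replaces triethylammonium by protons in the cold to limit hydrolysis of the sulfates.

## Compound list

1 | 2,4,6-trihydroxybenzaldehyde | O=Cc1c(O)cc(O)cc1O | starting material
2 | 2,4-bis(benzyloxy)-6-hydroxybenzaldehyde | O=Cc1c(O)cc(OCc2ccccc2)cc1OCc1ccccc1 | intermediate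
3 | 3,4-dihydroxyphenylacetic acid | OC(=O)Cc1ccc(O)c(O)c1 | starting material
4 | methyl 3,4-dihydroxyphenylacetate | COC(=O)Cc1ccc(O)c(O)c1 | intermediate
5 | dichlorodiphenylmethane | ClC(Cl)(c1ccccc1)c1ccccc1 | starting material
6 | methyl (2,2-diphenyl-1,3-benzodioxol-5-yl)acetate | COC(=O)Cc1ccc2OC(c3ccccc3)(c3ccccc3)Oc2c1 | intermediate
7 | racemic methyl bromo(2,2-diphenyl-1,3-benzodioxol-5-yl)acetate | COC(=O)C(Br)c1ccc2OC(c3ccccc3)(c3ccccc3)Oc2c1 | intermediate
8 | racemic methyl 2-[3,5-bis(benzyloxy)-2-formylphenoxy]-2-(2,2-diphenyl-1,3-benzodioxol-5-yl)acetate | COC(=O)C(Oc1cc(OCc2ccccc2)cc(OCc2ccccc2)c1C=O)c1ccc2OC(c3ccccc3)(c3ccccc3)Oc2c1 | intermediate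
9 | racemic 2-[3,5-bis(benzyloxy)-2-(hydroxymethyl)phenoxy]-2-(2,2-diphenyl-1,3-benzodioxol-5-yl)ethanol | OCC(Oc1cc(OCc2ccccc2)cc(OCc2ccccc2)c1CO)c1ccc2OC(c3ccccc3)(c3ccccc3)Oc2c1 | intermediate
10 | racemic 2,4-bis(benzyloxy)-6-[1-(2,2-diphenyl-1,3-benzodioxol-5-yl)-2-oxoethoxy]benzaldehyde | O=Cc1c(OCc2ccccc2)cc(OCc2ccccc2)cc1OC(C=O)c1ccc2OC(c3ccccc3)(c3ccccc3)Oc2c1 | intermediate
11 | racemic trans-5,7-bis(benzyloxy)-2-(2,2-diphenyl-1,3-benzodioxol-5-yl)-3-hydroxychroman-4-one, drawn as 2R,3R | O=C1c2c(OCc3ccccc3)cc(OCc3ccccc3)cc2O[C@H](c2ccc3OC(c4ccccc4)(c4ccccc4)Oc3c2)[C@H]1O | intermediate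
12 | 5,7-bis(benzyloxy)-2-(2,2-diphenyl-1,3-benzodioxol-5-yl)-3-hydroxy-4H-chromen-4-one | O=c1c(O)c(-c2ccc3OC(c4ccccc4)(c4ccccc4)Oc3c2)oc2cc(OCc3ccccc3)cc(OCc3ccccc3)c12 | intermediate
13 | 3,5,7-tris(benzyloxy)-2-(2,2-diphenyl-1,3-benzodioxol-5-yl)-4H-chromen-4-one | O=c1c(OCc2ccccc2)c(-c2ccc3OC(c4ccccc4)(c4ccccc4)Oc3c2)oc2cc(OCc3ccccc3)cc(OCc3ccccc3)c12 | intermediate
14 | 3,5,7-tris(benzyloxy)-2-(3,4-dihydroxyphenyl)-4H-chromen-4-one | O=c1c(OCc2ccccc2)c(-c2ccc(O)c(O)c2)oc2cc(OCc3ccccc3)cc(OCc3ccccc3)c12 | intermediate
15 | bis(triethylammonium) 4-[3,5,7-tris(benzyloxy)-4-oxo-4H-chromen-2-yl]-1,2-phenylene bis(sulfate) | O=c1c(OCc2ccccc2)c(-c2ccc(OS(=O)(=O)[O-])c(OS(=O)(=O)[O-])c2)oc2cc(OCc3ccccc3)cc(OCc3ccccc3)c12.CC[NH+](CC)CC.CC[NH+](CC)CC | intermediate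
16 | bis(triethylammonium) 4-(3,5,7-trihydroxy-4-oxo-4H-chromen-2-yl)-1,2-phenylene bis(sulfate) | O=c1c(O)c(-c2ccc(OS(=O)(=O)[O-])c(OS(=O)(=O)[O-])c2)oc2cc(O)cc(O)c12.CC[NH+](CC)CC.CC[NH+](CC)CC | intermediate
17 | 4-(3,5,7-trihydroxy-4-oxo-4H-chromen-2-yl)-1,2-phenylene bis(hydrogen sulfate) (quercetin 3',4'-disulfate) | O=c1c(O)c(-c2ccc(OS(=O)(=O)O)c(OS(=O)(=O)O)c2)oc2cc(O)cc(O)c12 | target

## Step count and least certain steps

Total: 13 steps. Longest linear sequence: 12 steps (steps 2 to 13, from 3). The ring A branch is step 1 and joins at step 5.

**Step 8 (key step).** The very acidic alpha-aryl-alpha-aryloxy aldehyde may enolise and then close by aldol reaction or oligomerise before the carbene adduct cyclises. Attack at the electron-rich, doubly ortho-substituted formyl group may be slow. Air may oxidise the Breslow intermediate. The fallback sets out from 10 and forms the same C3–C4 bond reductively. SmI2 in THF with t-BuOH at −78 °C should give, by intramolecular pinacol coupling, 5,7-bis(benzyloxy)-2-(2,2-diphenyl-1,3-benzodioxol-5-yl)chromane-3,4-diol F1 as a mixture of diastereomers. MnO2 in CH2Cl2 should then oxidise only the benzylic C4 carbinol, and the route is rejoined at 11.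

**Step 5.** The base may trigger aldol closure of the acidic alpha-hydrogen of the product onto the ortho formyl group. The labile benzylic bromide may also solvolyse or self-condense faster than the hindered, hydrogen-bonded phenol is alkylated. The fallback sets out from 6 and 2 and avoids base and bromide 7. Diazo transfer to 6 (4-acetamidobenzenesulfonyl azide, DBU, MeCN) gives methyl diazo(2,2-diphenyl-1,3-benzodioxol-5-yl)acetate F2. Rh2(OAc)4-catalysed O–H insertion of its carbenoid into phenol 2 in CH2Cl2 then gives the ether under neutral conditions, and the route is rejoined at 8.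

**Step 9.** The enolised ketol may open by beta-elimination of the O1 phenoxide and contract to benzofuranone-type products. HI at 100 °C may also remove the O5 benzyl group or the ketal, and ring A may be iodinated. The fallback sets out from 11 and oxidises the C3 carbinol directly instead of halogenating the enol. Swern oxidation ((COCl)2, DMSO, CH2Cl2, −78 °C, then Et3N) gives racemic 5,7-bis(benzyloxy)-2-(2,2-diphenyl-1,3-benzodioxol-5-yl)chromane-3,4-dione F3, which enolises on warming with the amine, and the route is rejoined at 12.

**Step 12 (with the isolation in step 13).** The second sulfation next to an anionic sulfate may stay incomplete because of charge repulsion and crowding. Sulfate may also be lost by acid-catalysed hydrolysis during isolation or in the final proton exchange. The fallback sets out from 14 and uses neutral, chromatographable sulfate diesters.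
- 2,2,2-Trichloroethyl chlorosulfate with Et3N and DMAP in THF gives 3,5,7-tris(benzyloxy)-2-{3,4-bis[(2,2,2-trichloroethoxy)sulfonyloxy]phenyl}-4H-chromen-4-one F4.
- Zn dust and HCO2NH4 in MeOH remove the trichloroethyl groups by reductive fragmentation to give diammonium 4-[3,5,7-tris(benzyloxy)-4-oxo-4H-chromen-2-yl]-1,2-phenylene bis(sulfate) F5.
- Hydrogenolysis over Pd/C gives diammonium 4-(3,5,7-trihydroxy-4-oxo-4H-chromen-2-yl)-1,2-phenylene bis(sulfate) F6, and cold proton exchange as in step 13 rejoins the route at 17.

**Step 1.** Over-benzylation, under-benzylation and C-benzylation of the electron-rich ring may give poor selectivity for the 2,4-diether. The fallback sets out from 1. Exhaustive benzylation (excess BnBr, K2CO3, DMF, 60 °C) gives 2,4,6-tris(benzyloxy)benzaldehyde F7. Chelation-controlled cleavage of one ortho benzyl ether with MgBr2·OEt2 in toluene–Et2O at reflux then rejoins the route at 2.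

## Further compounds

F1 | step 8 | 5,7-bis(benzyloxy)-2-(2,2-diphenyl-1,3-benzodioxol-5-yl)chromane-3,4-diol (racemic, mixture of diastereomers) | OC1c2c(OCc3ccccc3)cc(OCc3ccccc3)cc2OC(c2ccc3OC(c4ccccc4)(c4ccccc4)Oc3c2)C1O
F2 | step 5 | methyl diazo(2,2-diphenyl-1,3-benzodioxol-5-yl)acetate | COC(=O)C(=[N+]=[N-])c1ccc2OC(c3ccccc3)(c3ccccc3)Oc2c1
F3 | step 9 | racemic 5,7-bis(benzyloxy)-2-(2,2-diphenyl-1,3-benzodioxol-5-yl)chromane-3,4-dione | O=C1C(=O)c2c(OCc3ccccc3)cc(OCc3ccccc3)cc2OC1c1ccc2OC(c3ccccc3)(c3ccccc3)Oc2c1
F4 | step 12 | 3,5,7-tris(benzyloxy)-2-{3,4-bis[(2,2,2-trichloroethoxy)sulfonyloxy]phenyl}-4H-chromen-4-one | O=c1c(OCc2ccccc2)c(-c2ccc(OS(=O)(=O)OCC(Cl)(Cl)Cl)c(OS(=O)(=O)OCC(Cl)(Cl)Cl)c2)oc2cc(OCc3ccccc3)cc(OCc3ccccc3)c12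
F5 | step 12 | diammonium 4-[3,5,7-tris(benzyloxy)-4-oxo-4H-chromen-2-yl]-1,2-phenylene bis(sulfate) | O=c1c(OCc2ccccc2)c(-c2ccc(OS(=O)(=O)[O-])c(OS(=O)(=O)[O-])c2)oc2cc(OCc3ccccc3)cc(OCc3ccccc3)c12.[NH4+].[NH4+]
F6 | step 12 | diammonium 4-(3,5,7-trihydroxy-4-oxo-4H-chromen-2-yl)-1,2-phenylene bis(sulfate) | O=c1c(O)c(-c2ccc(OS(=O)(=O)[O-])c(OS(=O)(=O)[O-])c2)oc2cc(O)cc(O)c12.[NH4+].[NH4+]
F7 | step 1 | 2,4,6-tris(benzyloxy)benzaldehyde | O=Cc1c(OCc2ccccc2)cc(OCc2ccccc2)cc1OCc1ccccc1
A1 | alternative 1 | methyl 8-(benzyloxy)-9-(2,2-diphenyl-1,3-benzodioxol-5-yl)-3,5,7,9-tetraoxononanoate | COC(=O)CC(=O)CC(=O)CC(=O)C(OCc1ccccc1)C(=O)c1ccc2OC(c3ccccc3)(c3ccccc3)Oc2c1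
A2 | alternative 1 | 3-(benzyloxy)-2-(2,2-diphenyl-1,3-benzodioxol-5-yl)-5,7-dihydroxy-4H-chromen-4-one | O=c1c(OCc2ccccc2)c(-c2ccc3OC(c4ccccc4)(c4ccccc4)Oc3c2)oc2cc(O)cc(O)c12
A3 | alternative 2 | 2-iodobenzene-1,3,5-triyl triacetate | CC(=O)Oc1cc(OC(C)=O)c(I)c(OC(C)=O)c1
A4 | alternative 2 | 5-ethynyl-2,2-diphenyl-1,3-benzodioxole | C#Cc1ccc2OC(c3ccccc3)(c3ccccc3)Oc2c1
A5 | alternative 2 | carbon monoxide | [C-]#[O+]
A6 | alternative 2 | 2-(2,2-diphenyl-1,3-benzodioxol-5-yl)-5,7-dihydroxy-4H-chromen-4-one | O=c1cc(-c2ccc3OC(c4ccccc4)(c4ccccc4)Oc3c2)oc2cc(O)cc(O)c12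
A7 | alternative 3 | kojic acid, 5-hydroxy-2-(hydroxymethyl)-4H-pyran-4-one | O=c1cc(CO)occ1O
A8 | alternative 3 | 3-(benzyloxy)-6-(diazoacetyl)-2-(2,2-diphenyl-1,3-benzodioxol-5-yl)-4H-pyran-4-one | [N-]=[N+]=CC(=O)c1cc(=O)c(OCc2ccccc2)c(-c2ccc3OC(c4ccccc4)(c4ccccc4)Oc3c2)o1
A9 | alternative 3 | benzyl ethynyl ether | C#COCc1ccccc1
A10 | alternative 3 | 3,7-bis(benzyloxy)-2-(2,2-diphenyl-1,3-benzodioxol-5-yl)-5-hydroxy-4H-chromen-4-one | O=c1c(OCc2ccccc2)c(-c2ccc3OC(c4ccccc4)(c4ccccc4)Oc3c2)oc2cc(OCc3ccccc3)cc(O)c12
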